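Numbering: O1, C2 (lactone C=O), C3, C4, C5 (spiro), C6 (lactone C=O), O7, C8, C9; side chain C1′–C10′ on C8.
Enabling feature: C4 and C5 each carry one oxygen, one carboxyl carbon and one CH2 arm (C3, C9) and are configured 4R,5S. The C4–C5 unit is therefore a 2,3-dialkylated meso-tartaric acid with a latent mirror plane, and ring C5–C6–O7–C8–C9 is the γ-lactone of a pent-4-enoic acid.
Retrosynthetic cuts in order: C3–OH, O1–C2, C1′–C2′, then O7–C8 together with a C1′–I bond (iodolactone), C4–C5 (reductive dimerisation), and the allyl–carbonyl bond of an α-keto ester.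
Forward order: C4–C5 bond, ketal diacid, ring C5–C6–O7–C8–C9 first, second allyl arm cut down to C3–C2O2H, C9 chain fragment joined at C1′ through the derived epoxide, ring O1–C2–C3–C4–C5 second on removal of the ketal, C3 oxygen last.
Stereochemistry: relative C4/C5 by isolating the meso dimer. Absolute C4, C5 and C8 come from the chiral catalyst of the iodolactonisation, with C8 tied to C5 by the cis preference of the closing ring. C3 is set by attack on the lactone enolate anti to the C4 lithium alkoxide.
Key step: step 5

Assumption: the sense of induction of the binaphthyl catalyst on this new substrate class cannot be read from a model, so whichever of its two equally accessible antipodes delivers the drawn lactone in a pilot run is taken.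

Step 1
Reactants: 1 dimethyl oxalate; 2 allylmagnesium bromide (commercial 1.0 M solution in Et2O)
Product: 4 methyl 2-oxopent-4-enoate, via magnesium hemiketal adduct 3 (not isolated)
Conditions: 1 (1.3 equiv), THF/Et2O, −78 °C, slow addition of 2; 1 M HCl quench at −78 °C
Reagents that add atoms: none
Why: Grignard mono-acylation with a dialkyl oxalate works because adduct 3 is held as a magnesium chelate at −78 °C and releases the ketone only in the cold acidic quench, which should exclude a second addition and avoid base-induced migration of the double bond into conjugation.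

Step 2
Reactants: 4 methyl 2-oxopent-4-enoate (two molecules)
Product: 5 dimethyl (2R,3S)-2,3-dihydroxy-2,3-di(prop-2-enyl)butanedioate (meso)
Conditions: [Ir(ppy)2(dtbbpy)]PF6 (1 mol %), Hantzsch ester (0.6 equiv), CH2Cl2, blue LED, rt; chromatographic separation of the meso from the chiral diastereomer
Reagents that add atoms: none
Why: Pinacol-type reductive dimerisation of an α-keto ester under photoredox conditions relies on single-electron reduction of the keto group and head-to-head radical coupling that is faster than any addition to the unactivated vinyl group; the C4–C5 bond and both quaternary carbinols arise at once without useful diastereocontrol, so the meso isomer is secured by separation (its ketal in the next step should show two different ketal methyl signals, that of the chiral isomer only one).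

Step 3
Reactants: 5 meso diol
Product: 6 dimethyl (4R,5S)-2,2-dimethyl-4,5-di(prop-2-enyl)-1,3-dioxolane-4,5-dicarboxylate (meso; allyl groups cis)
Conditions: 2-methoxypropene (5 equiv), CSA (10 mol %), CH2Cl2, 0 °C → rt
Reagents that add atoms: 2-methoxypropene, C=C(C)OC
Why: Acid-catalysed ketalisation with an enol ether is driven strongly enough to close the dioxolane on two hindered, electron-poor tertiary hydroxyls, touches no stereocentre and keeps the mirror plane.

Step 4
Reactants: 6 meso ketal diester
Product: 7 (4R,5S)-2,2-dimethyl-4,5-di(prop-2-enyl)-1,3-dioxolane-4,5-dicarboxylic acid (meso)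
Conditions: KOH (8 equiv), MeOH/H2O 4:1, 65 °C; then 1 M HCl, 0 °C, pH 2
Reagents that add atoms: potassium hydroxide, [K+].[OH-]
Why: Saponification of the two hindered but α-oxygen-activated methyl esters needs heat and excess hydroxide, which ketal and isolated alkenes tolerate, nothing can epimerise because there is no α-hydrogen, and brief cold acidification frees the diacid without loss of the ketal.

Step 5
Reactants: 7 meso ketal diacid
Product: 8 (4R,5S,8S)-8-(iodomethyl)-2,2-dimethyl-6-oxo-4-(prop-2-enyl)-1,3,7-trioxaspiro[4.4]nonane-4-carboxylic acid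
Conditions: NIS (1.0 equiv), 2′-[(butylsulfanyl)methyl]-1,1′-binaphthalen-2-ol (10 mol %, the enantiomer that gives the (4R,5S,8S) lactone), CH2Cl2/toluene 1:1, −78 → −60 °C, dark
Reagents that add atoms: N-iodosuccinimide, O=C1CCC(=O)N1I
Why: Proposed new method: the Lewis-basic sulfur takes I+ from NIS while the naphthol OH hydrogen-bonds one carboxyl group, so the iodonium ion is built on the allyl group geminal to the bound carboxyl and is opened anti by that carboxyl oxygen at the internal alkene carbon. The closest known reaction type is the catalytic enantioselective desymmetrising halolactonisation of α,α-diallyl carboxylic acids; new here are the meso diacid with two acid/alkene pairs and the α-oxygenated quaternary centres. The only ring closed is the γ-lactone C5–C6–O7–C8–C9, by 5-exo-trig attack that forms O7–C8 and leaves iodine on the exocyclic carbon C1′. C8 is set by the alkene face the catalyst selects, and because the forming envelope places CH2I and the larger α-substituent C4 (rather than O1) pseudo-equatorial and hence cis, a given C8 configuration can arise without strain from only one of the two enantiotopic halves, which fixes C5 as S and C4 as R. The step needs mono- over bis-cyclisation (one equivalent of NIS at low temperature, and the second cyclisation preferentially removes the minor enantiomer, whose free half is the one the catalyst prefers), geminal over vicinal carboxyl attack (the vicinal carboxyl sits on the opposite face of the dioxolane and would need a trans-fused δ-lactone) and lactone over ether formation (both tertiary oxygens are locked in the ketal).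

Step 6
Reactants: 8 iodolactone acid
Product: 10 (4R,5S,8S)-8-(iodomethyl)-2,2-dimethyl-6-oxo-4-(2-oxoethyl)-1,3,7-trioxaspiro[4.4]nonane-4-carboxylic acid, via secondary ozonide 9 (not isolated)
Conditions: O3, CH2Cl2, −78 °C (Sudan III end point); PPh3 (1.1 equiv), −78 °C → rt
Reagents that add atoms: ozone, [O-][O+]=O
Why: Ozonolysis with reductive work-up is selective because the monosubstituted alkene consumes ozone far faster than primary iodide, lactone or ketal, the indicator prevents over-oxidation, and loss of the terminal CH2 turns the remaining allyl arm into C3H2–C2HO before any other alkene is present in the molecule.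

Step 7
Reactants: 10 aldehyde acid
Product: 11 (4R,5S,8S)-4-(carboxymethyl)-8-(iodomethyl)-2,2-dimethyl-6-oxo-1,3,7-trioxaspiro[4.4]nonane-4-carboxylic acid
Conditions: NaClO2, NaH2PO4, 2-methyl-2-butene, t-BuOH/H2O, 0 °C → rt
Reagents that add atoms: sodium chlorite, [Na+].[O-]Cl=O
Why: Pinnick oxidation raises C2 to the carboxylic acid under buffered conditions with 2-methyl-2-butene trapping hypochlorous acid, so iodide, lactone and ketal should survive and no stereocentre is affected.

Step 8
Reactants: 11 iodolactone diacid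
Product: 12 tert-butyl (4R,5S,8S)-4-(2-tert-butoxy-2-oxoethyl)-8-(iodomethyl)-2,2-dimethyl-6-oxo-1,3,7-trioxaspiro[4.4]nonane-4-carboxylate
Conditions: O-tert-butyl-N,N′-diisopropylisourea (6 equiv), CH2Cl2, rt → 40 °C
Reagents that add atoms: O-tert-butyl-N,N′-diisopropylisourea, CC(C)NC(=NC(C)C)OC(C)(C)C
Why: Esterification with an O-tert-butyl isourea alkylates both carboxyl groups under neutral conditions regardless of the hindrance at C4, and tert-butyl esters are chosen because they resist methoxide and organometallic reagents in the next two steps.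

Step 9
Reactants: 12 iodolactone di-tert-butyl ester
Product: 14 4-tert-butyl 5-methyl (4R,5S)-4-(2-tert-butoxy-2-oxoethyl)-2,2-dimethyl-5-{[(2S)-oxiran-2-yl]methyl}-1,3-dioxolane-4,5-dicarboxylate, via iodohydrin methyl ester 13 (not isolated)
Conditions: K2CO3 (2 equiv), MeOH, 0 °C → rt
Reagents that add atoms: methanol, CO
Why: Base-induced methanolysis of an iodolactone opens the α-oxygen-activated carbonyl C6 to 13, whose C8 oxygen displaces the neighbouring iodide in an irreversible Williamson-type 3-exo-tet closure with the C8–O7 bond and configuration retained, which replaces a fragmentation-prone β-acyloxy iodide by an electrophile that organocopper reagents open cleanly.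

Step 10
Reactants: 14 epoxy ester; 15 9-bromonon-1-ene
Product: 18 tert-butyl (4R,5S,8R)-4-(2-tert-butoxy-2-oxoethyl)-8-(dec-9-enyl)-2,2-dimethyl-6-oxo-1,3,7-trioxaspiro[4.4]nonane-4-carboxylate, via non-8-enylmagnesium bromide 16 (not isolated), via hydroxy ester 17 (not isolated)
Conditions: 15, Mg, THF, rt → 40 °C; then CuI (15 mol %), 14, THF, −40 °C → rt; aq NH4Cl
Reagents that add atoms: none
Why: Copper-catalysed opening of a terminal epoxide by a Grignard reagent occurs at the unsubstituted carbon C1′, so the C8–O7 bond and its configuration are untouched, and the magnesium alkoxide of 17 then closes onto the geminal methyl ester (the tert-butyl esters cannot compete) to restore the γ-lactone.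

Step 11
Reactants: 18 decenyl spirolactone ketal
Product: 20 (4R,5S,8R)-8-(dec-9-enyl)-4-hydroxy-2,6-dioxo-1,7-dioxaspiro[4.4]nonane-4-carboxylic acid, via dihydroxy diacid 19 (not isolated)
Conditions: TFA/CH2Cl2/H2O 10:10:1, 0 °C → rt
Reagents that add atoms: none
Why: Acid hydrolysis of the ketal and acidolysis of both tert-butyl esters free 19, in which only the C5 hydroxyl and the C2 carboxyl can form a five-membered ring, so γ-lactonisation closes O1–C2 without touching any stereocentre while the C8 lactone stays closed.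

Step 12
Reactants: 20 bislactone hydroxy acid
Product: 21 tert-butyl (4R,5S,8R)-8-(dec-9-enyl)-4-hydroxy-2,6-dioxo-1,7-dioxaspiro[4.4]nonane-4-carboxylate
Conditions: O-tert-butyl-N,N′-diisopropylisourea (3 equiv), CH2Cl2, rt
Reagents that add atoms: O-tert-butyl-N,N′-diisopropylisourea, CC(C)NC(=NC(C)C)OC(C)(C)C
Why: O-Alkylation of the acid with an O-tert-butyl isourea transfers the tert-butyl group to the carboxylate under neutral conditions, so it is indifferent to hindrance and leaves the tertiary hydroxyl, both lactones and the alkene alone.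

Step 13
Reactants: 21 bislactone tert-butyl ester
Product: 23 tert-butyl (3R,4R,5S,8R)-8-(dec-9-enyl)-3,4-dihydroxy-2,6-dioxo-1,7-dioxaspiro[4.4]nonane-4-carboxylate, via dilithium dianion 22 (not isolated)
Conditions: LDA (2.3 equiv), THF, −78 °C; (+)-(camphorsulfonyl)oxaziridine (1.5 equiv), −78 °C; AcOH quench at −78 °C
Reagents that add atoms: (+)-(camphorsulfonyl)oxaziridine, CC1(C)[C@@H]2CC[C@]13CS(=O)(=O)N4O[C@@]34C2
Why: Davis-type enolate oxidation of a β-hydroxy lactone dianion works because the first equivalent of base turns the C4 hydroxyl into an alkoxide that cannot leave, so the only possible enolate (C2–C3) does not eliminate, and the oxaziridine should deliver oxygen to the face anti to that solvated alkoxide, as electrophiles do with β-hydroxy-γ-butyrolactone dianions, which places the new hydroxyl trans to the C4 hydroxyl (3R).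

Step 14
Reactants: 23 dihydroxy bislactone tert-butyl ester
Product: 24 (3R,4R,5S,8R)-8-(dec-9-enyl)-3,4-dihydroxy-2,6-dioxo-1,7-dioxaspiro[4.4]nonane-4-carboxylic acid (CNP0281847.1)
Conditions: TFA/CH2Cl2 1:3, 0 °C → rt
Reagents that add atoms: none
Why: Acidolysis of a tert-butyl ester by alkyl–oxygen cleavage needs neither nucleophile nor base, so no lactone is opened, C3 cannot epimerise, and the short exposure to diluted acid should spare the terminal alkene.

Compound list
1 | dimethyl oxalate | COC(=O)C(=O)OC | starting material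
2 | allylmagnesium bromide | C=CC[Mg]Br | starting material
3 | bromomagnesium hemiketal adduct of 1 and 2 (not isolated) | C=CCC(OC)(O[Mg]Br)C(=O)OC | intermediate
4 | methyl 2-oxopent-4-enoate | C=CCC(=O)C(=O)OC | intermediate
5 | dimethyl (2R,3S)-2,3-dihydroxy-2,3-di(prop-2-enyl)butanedioate (meso) | C=CC[C@@](O)(C(=O)OC)[C@](O)(CC=C)C(=O)OC | intermediate
6 | dimethyl (4R,5S)-2,2-dimethyl-4,5-di(prop-2-enyl)-1,3-dioxolane-4,5-dicarboxylate (meso) | C=CC[C@]1(C(=O)OC)OC(C)(C)O[C@@]1(CC=C)C(=O)OC | intermediate
7 | (4R,5S)-2,2-dimethyl-4,5-di(prop-2-enyl)-1,3-dioxolane-4,5-dicarboxylic acid (meso; key-step precursor) | C=CC[C@]1(C(=O)O)OC(C)(C)O[C@@]1(CC=C)C(=O)O | intermediate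
8 | (4R,5S,8S)-8-(iodomethyl)-2,2-dimethyl-6-oxo-4-(prop-2-enyl)-1,3,7-trioxaspiro[4.4]nonane-4-carboxylic acid (key-step product) | IC[C@@H]1C[C@@]2(OC(C)(C)O[C@@]2(CC=C)C(=O)O)C(=O)O1 | intermediate
9 | secondary ozonide of 8 (1,2,4-trioxolan-3-ylmethyl group on C4; not isolated) | IC[C@@H]1C[C@@]2(OC(C)(C)O[C@@]2(CC3OCOO3)C(=O)O)C(=O)O1 | intermediate
10 | (4R,5S,8S)-8-(iodomethyl)-2,2-dimethyl-6-oxo-4-(2-oxoethyl)-1,3,7-trioxaspiro[4.4]nonane-4-carboxylic acid | IC[C@@H]1C[C@@]2(OC(C)(C)O[C@@]2(CC=O)C(=O)O)C(=O)O1 | intermediate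
11 | (4R,5S,8S)-4-(carboxymethyl)-8-(iodomethyl)-2,2-dimethyl-6-oxo-1,3,7-trioxaspiro[4.4]nonane-4-carboxylic acid | IC[C@@H]1C[C@@]2(OC(C)(C)O[C@@]2(CC(=O)O)C(=O)O)C(=O)O1 | intermediate
12 | tert-butyl (4R,5S,8S)-4-(2-tert-butoxy-2-oxoethyl)-8-(iodomethyl)-2,2-dimethyl-6-oxo-1,3,7-trioxaspiro[4.4]nonane-4-carboxylate | IC[C@@H]1C[C@@]2(OC(C)(C)O[C@@]2(CC(=O)OC(C)(C)C)C(=O)OC(C)(C)C)C(=O)O1 | intermediate
13 | 4-tert-butyl 5-methyl (4R,5S)-4-(2-tert-butoxy-2-oxoethyl)-5-[(2S)-2-hydroxy-3-iodopropyl]-2,2-dimethyl-1,3-dioxolane-4,5-dicarboxylate (not isolated) | IC[C@@H](O)C[C@@]1(OC(C)(C)O[C@@]1(CC(=O)OC(C)(C)C)C(=O)OC(C)(C)C)C(=O)OC | intermediate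
14 | 4-tert-butyl 5-methyl (4R,5S)-4-(2-tert-butoxy-2-oxoethyl)-2,2-dimethyl-5-{[(2S)-oxiran-2-yl]methyl}-1,3-dioxolane-4,5-dicarboxylate | C1O[C@H]1C[C@@]2(OC(C)(C)O[C@@]2(CC(=O)OC(C)(C)C)C(=O)OC(C)(C)C)C(=O)OC | intermediate
15 | 9-bromonon-1-ene | C=CCCCCCCCBr | starting material
16 | non-8-enylmagnesium bromide (not isolated) | C=CCCCCCCC[Mg]Br | intermediate
17 | 4-tert-butyl 5-methyl (4R,5S)-4-(2-tert-butoxy-2-oxoethyl)-5-[(2R)-2-hydroxydodec-11-enyl]-2,2-dimethyl-1,3-dioxolane-4,5-dicarboxylate (not isolated) | C=CCCCCCCCC[C@@H](O)C[C@@]1(OC(C)(C)O[C@@]1(CC(=O)OC(C)(C)C)C(=O)OC(C)(C)C)C(=O)OC | intermediate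
18 | tert-butyl (4R,5S,8R)-4-(2-tert-butoxy-2-oxoethyl)-8-(dec-9-enyl)-2,2-dimethyl-6-oxo-1,3,7-trioxaspiro[4.4]nonane-4-carboxylate | C=CCCCCCCCC[C@@H]1C[C@@]2(OC(C)(C)O[C@@]2(CC(=O)OC(C)(C)C)C(=O)OC(C)(C)C)C(=O)O1 | intermediate
19 | (2R)-2-[(3S,5R)-5-(dec-9-enyl)-3-hydroxy-2-oxooxolan-3-yl]-2-hydroxybutanedioic acid (not isolated) | C=CCCCCCCCC[C@@H]1C[C@](O)([C@](O)(CC(=O)O)C(=O)O)C(=O)O1 | intermediate
20 | (4R,5S,8R)-8-(dec-9-enyl)-4-hydroxy-2,6-dioxo-1,7-dioxaspiro[4.4]nonane-4-carboxylic acid | C=CCCCCCCCC[C@@H]1C[C@@]2(OC(=O)C[C@]2(O)C(=O)O)C(=O)O1 | intermediate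
21 | tert-butyl (4R,5S,8R)-8-(dec-9-enyl)-4-hydroxy-2,6-dioxo-1,7-dioxaspiro[4.4]nonane-4-carboxylate | C=CCCCCCCCC[C@@H]1C[C@@]2(OC(=O)C[C@]2(O)C(=O)OC(C)(C)C)C(=O)O1 | intermediate
22 | dilithium C4-alkoxide C2–C3 enolate of 21 (not isolated) | [Li+].[Li+].C=CCCCCCCCC[C@@H]1C[C@@]2(OC([O-])=C[C@]2([O-])C(=O)OC(C)(C)C)C(=O)O1 | intermediate
23 | tert-butyl (3R,4R,5S,8R)-8-(dec-9-enyl)-3,4-dihydroxy-2,6-dioxo-1,7-dioxaspiro[4.4]nonane-4-carboxylate | C=CCCCCCCCC[C@@H]1C[C@@]2(OC(=O)[C@H](O)[C@]2(O)C(=O)OC(C)(C)C)C(=O)O1 | intermediate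
24 | (3R,4R,5S,8R)-8-(dec-9-enyl)-3,4-dihydroxy-2,6-dioxo-1,7-dioxaspiro[4.4]nonane-4-carboxylic acid | C=CCCCCCCCC[C@@H]1C[C@@]2(OC(=O)[C@H](O)[C@]2(O)C(=O)O)C(=O)O1 | target

Total step count: 14 (the Grignard reagent is made and used within step 10).
Longest linear sequence: 14 steps, from 1 to 24.

Steps most likely to fail

1. Step 5. The catalyst may not discriminate well enough between the enantiotopic halves, or between the faces of an unactivated monosubstituted alkene. Uncatalysed background cyclisation may also erode the selectivity. The fallback uses known chemistry only, sets out from 7 and returns at 8. Dehydration of 7 with acetic anhydride gives the bicyclic meso anhydride F1. Cinchona-alkaloid-catalysed desymmetrising alcoholysis with 4-methoxybenzyl alcohol uses a quinine- or quinidine-derived bifunctional catalyst, the pseudo-enantiomer that opens the required half being chosen by trial. It gives the 4-methoxybenzyl hemiester F2, in which the absolute configuration of C4 and C5 is already fixed. Because only one carboxyl is free, ordinary iodolactonisation (NIS, CH2Cl2) can close only the wanted half. It gives the iodolactone 4-methoxybenzyl ester F3, with C8 under the cis preference of the substrate and chromatographic removal of the epimer. TFA/anisole in CH2Cl2 at 0 °C removes the ester and delivers 8.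

2. Step 13. The tertiary alkoxide may undergo retro-aldol fragmentation before oxygen transfer. Facial selectivity may also be poor, because the tert-butyl ester crowds the face that has to be attacked. The fallback avoids strong base and sets C3 by reduction; it sets out from 21 and returns at 23. Soft enolisation with TMSOTf/Et3N gives the O-silylated silyl ketene acetal F4. Rubottom oxidation with one equivalent of dimethyldioxirane at −78 °C attacks the ketene acetal far faster than the terminal alkene and gives the bis(trimethylsilyl) ether F5 without regard to the C3 configuration. HF·pyridine gives the C3-epimeric diol F6, and Dess–Martin periodinane gives the 3-oxo lactone F7. Hydroxyl-directed reduction with Me4NBH(OAc)3 in MeCN/AcOH delivers hydride from the face of the C4 hydroxyl, so the new hydroxyl is trans to it, which is 23.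

3. Step 11. The electron-poor, fully substituted ketal may need forcing acid, under which addition of acid to the terminal double bond, or its migration, sets in. The fallback carries out the acid step before any chain alkene is present; it sets out from 12 and returns at 21. TFA/CH2Cl2/H2O converts 12 into the iodo bislactone acid F8, and the O-tert-butyl isourea gives the iodo bislactone tert-butyl ester F9. Copper-catalysed sp3–sp3 coupling of the primary iodide then joins C1′–C2′ directly to give 21. This coupling uses Grignard reagent 16 (three equivalents, the first deprotonating the C4 hydroxyl) with Li2CuCl4 (5 mol %) in THF at −78 → −20 °C.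

Further compounds
F1 | step 5 | (3aR,6aS)-2,2-dimethyl-3a,6a-di(prop-2-enyl)furo[3,4-d][1,3]dioxole-4,6-dione (meso anhydride) | C=CC[C@@]12C(=O)OC(=O)[C@]1(CC=C)OC(C)(C)O2
F2 | step 5 | (4S,5R)-5-[(4-methoxybenzyl)oxycarbonyl]-2,2-dimethyl-4,5-di(prop-2-enyl)-1,3-dioxolane-4-carboxylic acid | C=CC[C@]1(C(=O)O)OC(C)(C)O[C@@]1(CC=C)C(=O)OCc2ccc(OC)cc2
F3 | step 5 | 4-methoxybenzyl (4R,5S,8S)-8-(iodomethyl)-2,2-dimethyl-6-oxo-4-(prop-2-enyl)-1,3,7-trioxaspiro[4.4]nonane-4-carboxylate | IC[C@@H]1C[C@@]2(OC(C)(C)O[C@@]2(CC=C)C(=O)OCc3ccc(OC)cc3)C(=O)O1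
F4 | step 13 | tert-butyl (4R,5S,8R)-8-(dec-9-enyl)-6-oxo-2,4-bis(trimethylsilyloxy)-1,7-dioxaspiro[4.4]non-2-ene-4-carboxylate | C=CCCCCCCCC[C@@H]1C[C@@]2(OC(O[Si](C)(C)C)=C[C@]2(O[Si](C)(C)C)C(=O)OC(C)(C)C)C(=O)O1
F5 | step 13 | tert-butyl 8-(dec-9-enyl)-2,6-dioxo-3,4-bis(trimethylsilyloxy)-1,7-dioxaspiro[4.4]nonane-4-carboxylate (C3 epimers; C4, C5 and C8 configured as in 23) | C=CCCCCCCCC[C@@H]1C[C@@]2(OC(=O)C(O[Si](C)(C)C)[C@]2(O[Si](C)(C)C)C(=O)OC(C)(C)C)C(=O)O1
F6 | step 13 | tert-butyl 8-(dec-9-enyl)-3,4-dihydroxy-2,6-dioxo-1,7-dioxaspiro[4.4]nonane-4-carboxylate (C3 epimers; C4, C5 and C8 configured as in 23) | C=CCCCCCCCC[C@@H]1C[C@@]2(OC(=O)C(O)[C@]2(O)C(=O)OC(C)(C)C)C(=O)O1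
F7 | step 13 | tert-butyl 8-(dec-9-enyl)-4-hydroxy-2,3,6-trioxo-1,7-dioxaspiro[4.4]nonane-4-carboxylate (C4, C5 and C8 configured as in 23) | C=CCCCCCCCC[C@@H]1C[C@@]2(OC(=O)C(=O)[C@]2(O)C(=O)OC(C)(C)C)C(=O)O1
F8 | step 11 | (4R,5S,8S)-4-hydroxy-8-(iodomethyl)-2,6-dioxo-1,7-dioxaspiro[4.4]nonane-4-carboxylic acid | IC[C@@H]1C[C@@]2(OC(=O)C[C@]2(O)C(=O)O)C(=O)O1
F9 | step 11 | tert-butyl (4R,5S,8S)-4-hydroxy-8-(iodomethyl)-2,6-dioxo-1,7-dioxaspiro[4.4]nonane-4-carboxylate | IC[C@@H]1C[C@@]2(OC(=O)C[C@]2(O)C(=O)OC(C)(C)C)C(=O)O1
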